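**Retrosynthetic overview**

1. The target (no stereocentres) is taken back by debenzylation, removal of the ring A C3 chlorine and removal of the 4-O-methyl group to the dibenzyl-protected depside 16, whose ring A is a plain 2,4-dihydroxy-6-propylbenzoate.
2. The strategy rests on ring A being a folded tetraketide: the depside carbonyl is chain C1, the ring A C2 and C4 oxygens are the chain C3 and C5 ketones, and ring A C6 with its propyl group is the chain C7 ketone plus C8–C10. Breaking the ring A C1–C6 bond gives the aryl 3,5,7-trioxodecanoate 14, which already carries the depside C(=O)–O link to the ring B C4 oxygen.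
3. The depside link of 14 comes from capture of an acylketene (from diketo-dioxinone 7) by the ring B phenol 12 under neutral conditions.
4. 7 arises from 2,2,6-trimethyl-4H-1,3-dioxin-4-one by two dienolate C-acylations (acetyl, then butanoyl); 12 arises from olivetolic acid by benzyl ester formation, temporary 4-O-allylation, 2-O-benzylation and deallylation.
5. Ring order: ring B is bought as olivetolic acid; ring A is the only ring formed (step 9).

Key step: step 9

Remark: ring A is the chlorinated acyl ring and ring B the olivetolic acid ring; chain locants C1–C10 refer to the 3,5,7-trioxodecanoyl unit, with C1 the depside carbonyl.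

**Route**

Step 1
Reactants: 1 butanoyl chloride
Product: 2 N-methoxy-N-methylbutanamide
Conditions: MeNH(OMe)·HCl, pyridine, CH2Cl2, 0 °C to rt
Reagents that add atoms: N,O-dimethylhydroxylamine hydrochloride, CNOC.Cl
Why: Acylation of the hydroxylamine nitrogen by an acid chloride (Weinreb amide formation) is fast and should be clean with pyridine as acid scavenger.

Step 2
Reactants: 3 2,2,6-trimethyl-4H-1,3-dioxin-4-one
Product: 5 2,2-dimethyl-6-(2-oxopropyl)-4H-1,3-dioxin-4-one, via lithium dienolate 4 (not isolated)
Conditions: LiN(SiMe3)2, THF, −78 °C; AcCl (0.5 equiv), −78 to −20 °C; aq. NH4Cl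
Reagents that add atoms: acetyl chloride, CC(=O)Cl
Why: γ-Deprotonation of the vinylogous ester gives the extended dienolate, which should be C-acylated at the exocyclic carbon (vinylogous Claisen acylation), a second equivalent of dienolate being consumed in deprotonating the more acidic product.

Step 3
Reactants: 5 2,2-dimethyl-6-(2-oxopropyl)-4H-1,3-dioxin-4-one; 2 N-methoxy-N-methylbutanamide
Product: 7 6-(2,4-dioxoheptyl)-2,2-dimethyl-4H-1,3-dioxin-4-one, via dilithium dianion 6 (not isolated)
Conditions: LiN(iPr)2 (2.2 equiv), THF, −78 °C; then 2, −78 to −40 °C; 1 M HCl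
Reagents that add atoms: none
Why: The β-dicarbonyl-type dianion should react at its last-formed terminal carbon, and the Weinreb ketone synthesis stops at the chelated tetrahedral adduct, so over-addition and O-acylation are suppressed.

Step 4
Reactants: 8 olivetolic acid (2,4-dihydroxy-6-pentylbenzoic acid)
Product: 9 benzyl 2,4-dihydroxy-6-pentylbenzoate
Conditions: BnBr (1.05 equiv), KHCO3, DMF, rt
Reagents that add atoms: benzyl bromide, BrCc1ccccc1
Why: Hydrogencarbonate deprotonates only the carboxylic acid, so SN2 alkylation of the carboxylate should give the ester without touching either phenol.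

Step 5
Reactants: 9 benzyl 2,4-dihydroxy-6-pentylbenzoate
Product: 10 benzyl 2-hydroxy-6-pentyl-4-(prop-2-en-1-yloxy)benzoate
Conditions: allyl bromide (1.05 equiv), K2CO3, acetone, 50 °C
Reagents that add atoms: allyl bromide, C=CCBr
Why: In this Williamson etherification the 2-OH is held in a hydrogen bond to the ester carbonyl and is far less acidic and nucleophilic, so one equivalent of halide should go to the 4-OH.

Step 6
Reactants: 10 benzyl 2-hydroxy-6-pentyl-4-(prop-2-en-1-yloxy)benzoate
Product: 11 benzyl 2-(benzyloxy)-6-pentyl-4-(prop-2-en-1-yloxy)benzoate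
Conditions: BnBr, K2CO3, DMF, 60 °C
Reagents that add atoms: benzyl bromide, BrCc1ccccc1
Why: More forcing Williamson conditions should alkylate the remaining chelated phenol, while the allyl ether and benzyl ester are inert at this temperature.

Step 7
Reactants: 11 benzyl 2-(benzyloxy)-6-pentyl-4-(prop-2-en-1-yloxy)benzoate
Product: 12 benzyl 2-(benzyloxy)-4-hydroxy-6-pentylbenzoate
Conditions: Pd(PPh3)4 (5 mol%), morpholine, THF, rt
Reagents that add atoms: none
Why: Zerovalent palladium ionises the allyl aryl ether to a π-allyl complex and phenoxide, and morpholine captures the allyl fragment (Tsuji–Trost deallylation), which should leave the benzyl ester and benzyl ether untouched.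

Step 8
Reactants: 7 6-(2,4-dioxoheptyl)-2,2-dimethyl-4H-1,3-dioxin-4-one; 12 benzyl 2-(benzyloxy)-4-hydroxy-6-pentylbenzoate
Product: 14 benzyl 2-(benzyloxy)-6-pentyl-4-[(3,5,7-trioxodecanoyl)oxy]benzoate, via acylketene 13 (not isolated)
Conditions: 12 (1.5 equiv), PhMe (0.2 M), 110 °C, 1 h; concentrate, use crude
Reagents that add atoms: none
Why: Thermal retro-hetero-Diels–Alder loss of acetone from the dioxinone gives the acylketene, and addition of the phenol O–H across the ketene under neutral conditions should give the aryl β-keto ester, excess phenol favouring intermolecular capture.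

Step 9
Reactants: 14 benzyl 2-(benzyloxy)-6-pentyl-4-[(3,5,7-trioxodecanoyl)oxy]benzoate
Product: 16 benzyl 2-(benzyloxy)-4-[(2,4-dihydroxy-6-propylbenzoyl)oxy]-6-pentylbenzoate, via aldol adduct 15 (not isolated)
Conditions: Et3N (3 equiv), CH2Cl2, 0 °C to rt; then HCl (4 M in dioxane), rt
Reagents that add atoms: none
Why: Triethylamine enolises the triketo ester, and chain C2 (between the ester C1 and the C3 ketone) adds to the C7 ketone to give the cyclohexanedione aldol adduct 15; loss of water on acidification and enolisation of the C3 and C5 carbonyls should then give the aromatic 2,4-dihydroxy-6-propylbenzoate with the new ring A C1–C6 bond. The closest known reaction type is the biomimetic aldol aromatisation of 3,5,7-triketo esters made by acylketene capture (resorcylate synthesis), applied here to an aryl ester. Ring A closes by a 6-(enolendo)-exo-trig aldol; no stereocentre remains, since the two of 15 are destroyed on aromatisation. The step needs chemoselectivity for the C2-to-C7 aldol over C6-to-C1 Claisen closure and over attack of the C5 enol oxygen on C1 (pyranone formation), both of which would expel the ring B phenoxide. This should be secured by a weak, non-chelating amine base in an aprotic solvent at low temperature (metal alkoxides, which favour Claisen closure, are avoided), by the C7 ketone being more electrophilic than the ester C1, and by the dehydration that makes the aldol irreversible.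

Step 10
Reactants: 16 benzyl 2-(benzyloxy)-4-[(2,4-dihydroxy-6-propylbenzoyl)oxy]-6-pentylbenzoate
Product: 17 benzyl 2-(benzyloxy)-4-[(2-hydroxy-4-methoxy-6-propylbenzoyl)oxy]-6-pentylbenzoate
Conditions: MeI (1.1 equiv), K2CO3 (1.1 equiv), acetone, rt
Reagents that add atoms: iodomethane, CI
Why: In this Williamson methylation the ring A 2-OH is hydrogen-bonded to the depside carbonyl and ring B has no free phenol, so the more acidic, unchelated ring A 4-OH should be the only site methylated.

Step 11
Reactants: 17 benzyl 2-(benzyloxy)-4-[(2-hydroxy-4-methoxy-6-propylbenzoyl)oxy]-6-pentylbenzoate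
Product: 18 benzyl 2-(benzyloxy)-4-[(3-chloro-2-hydroxy-4-methoxy-6-propylbenzoyl)oxy]-6-pentylbenzoate
Conditions: NCS (1.05 equiv), 2,2,6,6-tetramethylpiperidine (10 mol%), PhMe, 0 °C to rt
Reagents that add atoms: N-chlorosuccinimide, O=C1CCC(=O)N1Cl
Why: In this amine-catalysed ortho-chlorination of a phenol, the N-chloroamine formed in situ is hydrogen-bonded to the ring A 2-OH and should deliver chlorine to C3, the only free ortho position and one also activated by the neighbouring methoxy group, while ring B (no free phenol) is much less electron-rich.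

Step 12
Reactants: 18 benzyl 2-(benzyloxy)-4-[(3-chloro-2-hydroxy-4-methoxy-6-propylbenzoyl)oxy]-6-pentylbenzoate
Product: 19 4-[(3-chloro-2-hydroxy-4-methoxy-6-propylbenzoyl)oxy]-2-hydroxy-6-pentylbenzoic acid
Conditions: H2 (1 atm), 10% Pd/C, EtOAc, rt
Reagents that add atoms: none
Why: Catalytic hydrogenolysis of the benzylic C–O bonds of the ester and the ether under neutral conditions should free the acid and the ring B phenol, the electron-rich aryl chloride and the depside ester being expected to survive a short neutral hydrogenolysis.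

**Compound list**

1 | butanoyl chloride | CCCC(=O)Cl | starting material
2 | N-methoxy-N-methylbutanamide | CCCC(=O)N(C)OC | intermediate
3 | 2,2,6-trimethyl-4H-1,3-dioxin-4-one | CC1=CC(=O)OC(C)(C)O1 | starting material
4 | lithium 2,2-dimethyl-6-methylidene-6H-1,3-dioxin-4-olate (lithium dienolate of 3) | [Li+].[O-]C1=CC(=C)OC(C)(C)O1 | intermediate
5 | 2,2-dimethyl-6-(2-oxopropyl)-4H-1,3-dioxin-4-one | CC(=O)CC1=CC(=O)OC(C)(C)O1 | intermediate
6 | dilithium 2,2-dimethyl-6-(2-oxidoprop-2-en-1-ylidene)-6H-1,3-dioxin-4-olate (dianion of 5, double-bond geometry not defined) | [Li+].[Li+].C=C([O-])C=C1C=C([O-])OC(C)(C)O1 | intermediate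
7 | 6-(2,4-dioxoheptyl)-2,2-dimethyl-4H-1,3-dioxin-4-one | CCCC(=O)CC(=O)CC1=CC(=O)OC(C)(C)O1 | intermediate
8 | olivetolic acid (2,4-dihydroxy-6-pentylbenzoic acid) | CCCCCc1cc(O)cc(O)c1C(=O)O | starting material
9 | benzyl 2,4-dihydroxy-6-pentylbenzoate | CCCCCc1cc(O)cc(O)c1C(=O)OCc1ccccc1 | intermediate
10 | benzyl 2-hydroxy-6-pentyl-4-(prop-2-en-1-yloxy)benzoate | CCCCCc1cc(OCC=C)cc(O)c1C(=O)OCc1ccccc1 | intermediate
11 | benzyl 2-(benzyloxy)-6-pentyl-4-(prop-2-en-1-yloxy)benzoate | CCCCCc1cc(OCC=C)cc(OCc2ccccc2)c1C(=O)OCc1ccccc1 | intermediate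
12 | benzyl 2-(benzyloxy)-4-hydroxy-6-pentylbenzoate | CCCCCc1cc(O)cc(OCc2ccccc2)c1C(=O)OCc1ccccc1 | intermediate
13 | dec-1-ene-1,3,5,7-tetrone (acylketene) | CCCC(=O)CC(=O)CC(=O)C=C=O | intermediate
14 | benzyl 2-(benzyloxy)-6-pentyl-4-[(3,5,7-trioxodecanoyl)oxy]benzoate | CCCC(=O)CC(=O)CC(=O)CC(=O)Oc1cc(CCCCC)c(C(=O)OCc2ccccc2)c(OCc2ccccc2)c1 | intermediate
15 | benzyl 2-(benzyloxy)-4-[(2-hydroxy-4,6-dioxo-2-propylcyclohexane-1-carbonyl)oxy]-6-pentylbenzoate (aldol adduct; mixture of diastereomers and tautomers, no configuration defined) | CCCC1(O)CC(=O)CC(=O)C1C(=O)Oc1cc(CCCCC)c(C(=O)OCc2ccccc2)c(OCc2ccccc2)c1 | intermediate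
16 | benzyl 2-(benzyloxy)-4-[(2,4-dihydroxy-6-propylbenzoyl)oxy]-6-pentylbenzoate | CCCc1cc(O)cc(O)c1C(=O)Oc1cc(CCCCC)c(C(=O)OCc2ccccc2)c(OCc2ccccc2)c1 | intermediate
17 | benzyl 2-(benzyloxy)-4-[(2-hydroxy-4-methoxy-6-propylbenzoyl)oxy]-6-pentylbenzoate | CCCc1cc(OC)cc(O)c1C(=O)Oc1cc(CCCCC)c(C(=O)OCc2ccccc2)c(OCc2ccccc2)c1 | intermediate
18 | benzyl 2-(benzyloxy)-4-[(3-chloro-2-hydroxy-4-methoxy-6-propylbenzoyl)oxy]-6-pentylbenzoate | CCCc1cc(OC)c(Cl)c(O)c1C(=O)Oc1cc(CCCCC)c(C(=O)OCc2ccccc2)c(OCc2ccccc2)c1 | intermediate
19 | 4-[(3-chloro-2-hydroxy-4-methoxy-6-propylbenzoyl)oxy]-2-hydroxy-6-pentylbenzoic acid | CCCCCc1cc(OC(=O)c2c(CCC)cc(OC)c(Cl)c2O)cc(O)c1C(=O)O | target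

**Step count**

Total steps: 12. Longest linear sequence: 9 steps (steps 4 to 12, from olivetolic acid 8).

**Steps most likely to fail**

Step 9 (key step). The aldol closure may lose to Claisen closure onto C1 or to lactonisation by the C5 enol oxygen, each expelling the ring B phenoxide, because an aryloxide is a far better leaving group than the alkoxides of the usual triketo esters. The fallback builds ring A on an alkyl ester and attaches ring B afterwards; it sets out from 7 and returns at 17.
- 7 would be heated with benzyl alcohol in toluene to give benzyl 3,5,7-trioxodecanoate F1.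
- F1 would be cyclised with Cs2CO3 and aromatised with HCl to benzyl 2,4-dihydroxy-6-propylbenzoate F2.
- F2 would be methylated at the unchelated 4-OH (MeI, K2CO3, acetone) to benzyl 2-hydroxy-4-methoxy-6-propylbenzoate F3.
- F3 would be hydrogenolysed (H2, Pd/C) to 2-hydroxy-4-methoxy-6-propylbenzoic acid F4.
- F4 would be condensed with phenol 12 using trifluoroacetic anhydride in toluene, giving 17.

Step 8. Capture of the acylketene by its own enolised 1,3-diketone, or thermal lactonisation of the aryl ester once formed, may outpace capture by the weakly nucleophilic, ester-deactivated phenol. The fallback avoids ketene generation altogether; it sets out from 7 and returns at 17.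
- 7 would be treated with Et3N in CH2Cl2 at rt, where the aldol aromatisation proceeds with the dioxinone ring intact, to give 7-hydroxy-2,2-dimethyl-5-propyl-4H-1,3-benzodioxin-4-one F5.
- F5 would be O-methylated (MeI, K2CO3) to 7-methoxy-2,2-dimethyl-5-propyl-4H-1,3-benzodioxin-4-one F6.
- F6 would be hydrolysed with aqueous KOH in DMSO to 2-hydroxy-4-methoxy-6-propylbenzoic acid F4, the acid of the preceding fallback.
- F4 would be esterified with 12 by trifluoroacetic anhydride in toluene to reach 17.

Step 11. Ortho delivery of chlorine may be poor because the directing phenol is tied up in its hydrogen bond to the depside carbonyl, so chlorination para to the phenol (ring A C5) or double chlorination may intrude. The fallback uses bromine as a removable blocking group; it sets out from 17 and returns at the target 19.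
- 17 would be brominated para to the ring A phenol with N-bromosuccinimide in MeCN at 0 °C to give benzyl 2-(benzyloxy)-4-[(3-bromo-6-hydroxy-4-methoxy-2-propylbenzoyl)oxy]-6-pentylbenzoate F7 (bromine at ring A C5).
- F7 would be chlorinated at the one remaining ring A position, C3, with SO2Cl2 in CH2Cl2 to give benzyl 2-(benzyloxy)-4-[(3-bromo-5-chloro-6-hydroxy-4-methoxy-2-propylbenzoyl)oxy]-6-pentylbenzoate F8.
- F8 would be hydrogenolysed (H2, Pd/C, NaOAc, EtOAc), which should remove the aryl bromide and both benzyl groups much faster than the aryl chloride, giving 19.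

**Further compounds**

F1 | step 9 | benzyl 3,5,7-trioxodecanoate | CCCC(=O)CC(=O)CC(=O)CC(=O)OCc1ccccc1
F2 | step 9 | benzyl 2,4-dihydroxy-6-propylbenzoate | CCCc1cc(O)cc(O)c1C(=O)OCc1ccccc1
F3 | step 9 | benzyl 2-hydroxy-4-methoxy-6-propylbenzoate | CCCc1cc(OC)cc(O)c1C(=O)OCc1ccccc1
F4 | step 9 | 2-hydroxy-4-methoxy-6-propylbenzoic acid | CCCc1cc(OC)cc(O)c1C(=O)O
F5 | step 8 | 7-hydroxy-2,2-dimethyl-5-propyl-4H-1,3-benzodioxin-4-one | CCCc1cc(O)cc2OC(C)(C)OC(=O)c12
F6 | step 8 | 7-methoxy-2,2-dimethyl-5-propyl-4H-1,3-benzodioxin-4-one | CCCc1cc(OC)cc2OC(C)(C)OC(=O)c12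
F7 | step 11 | benzyl 2-(benzyloxy)-4-[(3-bromo-6-hydroxy-4-methoxy-2-propylbenzoyl)oxy]-6-pentylbenzoate | CCCc1c(Br)c(OC)cc(O)c1C(=O)Oc1cc(CCCCC)c(C(=O)OCc2ccccc2)c(OCc2ccccc2)c1
F8 | step 11 | benzyl 2-(benzyloxy)-4-[(3-bromo-5-chloro-6-hydroxy-4-methoxy-2-propylbenzoyl)oxy]-6-pentylbenzoate | CCCc1c(Br)c(OC)c(Cl)c(O)c1C(=O)Oc1cc(CCCCC)c(C(=O)OCc2ccccc2)c(OCc2ccccc2)c1
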